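**Strategy.** The route rests on opening the pyran ring at its two bonds to ring A, C4–C4a and O1–C8a. With C4 and O1 removed, ring A is a twofold-symmetric 4-iodo-2,6-bis(benzyloxy)phenyl isobutyl ketone whose iodine sits at C8a and whose two ortho C–H bonds (C4a, C8) are equivalent. One palladium/norbornene (Catellani-type) annulation joins it to an enantiopure anti γ-bromo alcohol carrying C2, C3 and the protected ring B: ortho C–H alkylation forges C4–C4a, ipso etherification forges O1–C8a. The bromo alcohol comes from a proline anti-aldol on one formyl group of a threefold-symmetric trialdehyde; hydrogenolysis of five benzyl ethers ends the synthesis.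

Key step: step 6

Remark: chroman numbering is used (O1, C2, C3, C4, C4a, C5–C8, C8a); ring A is the benzo ring, ring B the diformylphloroglucinol ring on C2; the target is the trans (2R,3S) isomer.
Assumption: N-methoxy-N,3-dimethylbutanamide (2) is taken as purchasable (otherwise one step from 3-methylbutanoyl chloride and N,O-dimethylhydroxylamine).

Step 1
Reactants: 1 1,3-difluoro-5-iodobenzene; 2 N-methoxy-N,3-dimethylbutanamide
Product: 4 1-(2,6-difluoro-4-iodophenyl)-3-methylbutan-1-one, via aryllithium 3 (not isolated)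
Conditions: LiN(iPr)2, THF, −78 °C; then 2, −78 → −40 °C; H2O
Reagents that add atoms: none
Why: Deprotonation occurs at the C–H flanked by both fluorines (most acidic site, iodine untouched at −78 °C), and the aryllithium acylates the N-methoxy-N-methylamide through a chelated tetrahedral adduct, a Weinreb ketone synthesis that stops at the ketone.

Step 2
Reactants: 4 1-(2,6-difluoro-4-iodophenyl)-3-methylbutan-1-one
Product: 5 1-[2,6-bis(benzyloxy)-4-iodophenyl]-3-methylbutan-1-one
Conditions: BnOH, NaH, THF, 0 → 60 °C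
Reagents that add atoms: benzyl alcohol, OCc1ccccc1
Why: Double nucleophilic aromatic substitution (SNAr) of the two fluorides ortho to the ketone by benzyloxide, fluoride being a far better nucleofuge than the para iodide in the addition–elimination mechanism.

Step 3
Reactants: 6 2,4,6-trihydroxybenzene-1,3,5-tricarbaldehyde
Product: 7 2,4,6-tris(benzyloxy)benzene-1,3,5-tricarbaldehyde
Conditions: BnBr, K2CO3, DMF, 60 °C
Reagents that add atoms: benzyl bromide, BrCc1ccccc1
Why: Williamson O-alkylation of the three acidic phenols; every ring carbon already carries a substituent, so the ambident phenoxide should be trapped on oxygen only.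

Step 4
Reactants: 7 2,4,6-tris(benzyloxy)benzene-1,3,5-tricarbaldehyde; 8 3-methylbutanal
Product: 10 2,4,6-tris(benzyloxy)-5-[(1R,2R)-1,3-dihydroxy-2-(propan-2-yl)propyl]benzene-1,3-dicarbaldehyde, via aldol aldehyde 9 (not isolated)
Conditions: 7 (3 equiv), L-proline (20 mol%), DMF, 4 °C, slow addition of 8; cold aqueous wash; then NaBH(OAc)3, AcOH, THF, −20 → 0 °C
Reagents that add atoms: none
Why: Proline enamine cross-aldol in which the E-enamine of 8 adds to the Re face of one formyl group of 7 (used in excess to favour mono-addition) in the hydrogen-bonded chair-like transition state, setting the (R) carbinol centre and the anti neighbour under catalyst control, followed by hydroxyl-directed NaBH(OAc)3 reduction of the aliphatic aldehyde, which the hindered, electron-rich aryl formyl groups should survive.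

Step 5
Reactants: 10 2,4,6-tris(benzyloxy)-5-[(1R,2R)-1,3-dihydroxy-2-(propan-2-yl)propyl]benzene-1,3-dicarbaldehyde
Product: 11 2,4,6-tris(benzyloxy)-5-[(1R,2S)-3-bromo-1-hydroxy-2-(propan-2-yl)propyl]benzene-1,3-dicarbaldehyde
Conditions: N-bromosuccinimide, PPh3, CH2Cl2, −20 → 0 °C
Reagents that add atoms: N-bromosuccinimide, O=C1CCC(=O)N1Br
Why: Appel-type bromination through an alkoxyphosphonium salt, selective for the primary over the hindered secondary benzylic hydroxyl and free of the phosphorus ylide that CBr4 would give with the formyl groups; no stereocentre is touched.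

Step 6
Reactants: 5 1-[2,6-bis(benzyloxy)-4-iodophenyl]-3-methylbutan-1-one; 11 2,4,6-tris(benzyloxy)-5-[(1R,2S)-3-bromo-1-hydroxy-2-(propan-2-yl)propyl]benzene-1,3-dicarbaldehyde
Product: 12 2,4,6-tris(benzyloxy)-5-[(2R,3S)-5,7-bis(benzyloxy)-6-(3-methylbutanoyl)-3-(propan-2-yl)-3,4-dihydro-2H-chromen-2-yl]benzene-1,3-dicarbaldehyde
Conditions: Pd(OAc)2 (10 mol%), RuPhos (20 mol%), 1-methylbicyclo[2.2.1]hept-2-ene (1 equiv), K2CO3, MeCN, 90 °C, slow addition of 11 to a slight excess of 5
Reagents that add atoms: none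
Why: Proposed new method: zerovalent palladium inserts into the C–I bond of 5, the bridgehead-substituted norbornene inserts, and the norbornyl–palladium palladates one of the two equivalent ortho C–H bonds (C4a) to a five-membered aryl–norbornyl palladacycle of divalent palladium; this is alkylated at the metal by the primary C–Br of 11 (tetravalent palladium), C(sp2)–C(sp3) reductive elimination makes C4–C4a, and β-carbon elimination expels the norbornene. The aryl–palladium left at C8a is captured by the tethered secondary alkoxide as a seven-membered oxapalladacycle, whose C(aryl)–O reductive elimination closes the six-membered pyran ring and makes O1–C8a. The closest known reaction type is the Catellani annulation of aryl iodides with epoxides to 2,3-dihydrobenzofurans and with bromoalkylamines to indolines and tetrahydroquinolines; the one-carbon-longer alcohol tether and the ortho-unsubstituted iodide are the new elements. No stereocentre is formed: C2 and C3 come from 11 and stay untouched, because alkylation occurs at the CH2Br carbon and the C2–O bond is never broken, so the trans-2,3 relationship is retained. The step needs mono- rather than double ortho-alkylation, which the twofold symmetry of 5 (either ortho C–H gives the same product), the bridgehead substituent on the norbornene (faster norbornene extrusion after the first alkylation) and the low standing concentration of 11 should secure; it also needs C–O reductive elimination to outrun β-hydride elimination of the alkoxide, for which the bulky biarylphosphine is chosen.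

Step 7
Reactants: 12 2,4,6-tris(benzyloxy)-5-[(2R,3S)-5,7-bis(benzyloxy)-6-(3-methylbutanoyl)-3-(propan-2-yl)-3,4-dihydro-2H-chromen-2-yl]benzene-1,3-dicarbaldehyde
Product: 13 2,4,6-trihydroxy-5-[(2R,3S)-5,7-dihydroxy-6-(3-methylbutanoyl)-3-(propan-2-yl)-3,4-dihydro-2H-chromen-2-yl]benzene-1,3-dicarbaldehyde
Conditions: H2 (1 atm), palladium on carbon (Pd/C), EtOAc, 23 °C
Reagents that add atoms: none
Why: Hydrogenolysis of the five aryl benzyl ethers in a non-protic solvent, the hydrogen-bonded formyl and acyl groups and the hindered C2–O1 ether being expected to react more slowly, so that no stereocentre is touched.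

**Compound list**
1 | 1,3-difluoro-5-iodobenzene | Fc1cc(I)cc(F)c1 | starting material
2 | N-methoxy-N,3-dimethylbutanamide | CC(C)CC(=O)N(C)OC | starting material
3 | (2,6-difluoro-4-iodophenyl)lithium (not isolated) | [Li]c1c(F)cc(I)cc1F | intermediate
4 | 1-(2,6-difluoro-4-iodophenyl)-3-methylbutan-1-one | CC(C)CC(=O)c1c(F)cc(I)cc1F | intermediate
5 | 1-[2,6-bis(benzyloxy)-4-iodophenyl]-3-methylbutan-1-one | CC(C)CC(=O)c1c(OCc2ccccc2)cc(I)cc1OCc1ccccc1 | intermediate
6 | 2,4,6-trihydroxybenzene-1,3,5-tricarbaldehyde | O=Cc1c(O)c(C=O)c(O)c(C=O)c1O | starting material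
7 | 2,4,6-tris(benzyloxy)benzene-1,3,5-tricarbaldehyde | O=Cc1c(OCc2ccccc2)c(C=O)c(OCc2ccccc2)c(C=O)c1OCc1ccccc1 | intermediate
8 | 3-methylbutanal | CC(C)CC=O | starting material
9 | (2S,3R)-3-hydroxy-2-(propan-2-yl)-3-[2,4,6-tris(benzyloxy)-3,5-diformylphenyl]propanal (not isolated) | O=C[C@@H](C(C)C)[C@H](c1c(OCc2ccccc2)c(C=O)c(OCc2ccccc2)c(C=O)c1OCc1ccccc1)O | intermediate
10 | 2,4,6-tris(benzyloxy)-5-[(1R,2R)-1,3-dihydroxy-2-(propan-2-yl)propyl]benzene-1,3-dicarbaldehyde | OC[C@@H](C(C)C)[C@H](c1c(OCc2ccccc2)c(C=O)c(OCc2ccccc2)c(C=O)c1OCc1ccccc1)O | intermediate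
11 | 2,4,6-tris(benzyloxy)-5-[(1R,2S)-3-bromo-1-hydroxy-2-(propan-2-yl)propyl]benzene-1,3-dicarbaldehyde | BrC[C@@H](C(C)C)[C@H](c1c(OCc2ccccc2)c(C=O)c(OCc2ccccc2)c(C=O)c1OCc1ccccc1)O | intermediate
12 | 2,4,6-tris(benzyloxy)-5-[(2R,3S)-5,7-bis(benzyloxy)-6-(3-methylbutanoyl)-3-(propan-2-yl)-3,4-dihydro-2H-chromen-2-yl]benzene-1,3-dicarbaldehyde | CC(C)CC(=O)c1c(OCc3ccccc3)cc2c(c1OCc1ccccc1)C[C@@H](C(C)C)[C@H](c1c(OCc3ccccc3)c(C=O)c(OCc3ccccc3)c(C=O)c1OCc1ccccc1)O2 | intermediate
13 | 2,4,6-trihydroxy-5-[(2R,3S)-5,7-dihydroxy-6-(3-methylbutanoyl)-3-(propan-2-yl)-3,4-dihydro-2H-chromen-2-yl]benzene-1,3-dicarbaldehyde | CC(C)CC(=O)c1c(O)cc2c(c1O)C[C@@H](C(C)C)[C@H](c1c(O)c(C=O)c(O)c(C=O)c1O)O2 | target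

**Count.** Total: 7 steps. Longest linear sequence: 5 steps (6 → 7 → 10 → 11 → 12 → 13).

**Steps most likely to fail**

1. Step 6 (Proposed new method). What may go wrong:
   - a second ortho C–H palladation before norbornene extrusion, leading to double alkylation;
   - slow reaction of the β-branched bromide with the palladacycle at a C–H flanked by a benzyloxy group;
   - base-induced Grob fragmentation or oxetane closure of the bromo alkoxide;
   - β-hydride elimination from the palladium alkoxide instead of C–O bond formation.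

   Fallback (known chemistry, stepwise; sets out from diol 10 and iodide 5, returns at 12): the primary hydroxyl of 10 is silylated (tert-butyldimethylsilyl chloride, imidazole, CH2Cl2) to the primary silyl ether F1. Buchwald–Hartwig etherification of 5 with the secondary hydroxyl of F1 (Pd2(dba)3, RockPhos, Cs2CO3, toluene, 90 °C) makes O1–C8a and gives the aryl ether F2. N-Iodosuccinimide with catalytic CF3CO2H in MeCN iodinates one of the two equivalent positions ortho to the new ether oxygen to give the aryl iodide F3. Bu4NF/AcOH in THF frees the primary alcohol F4, which I2/PPh3/imidazole converts into the primary iodide F5. Zinc dust/LiCl in THF should insert into the alkyl C–I bond only, giving the alkylzinc iodide F6, and Pd(OAc)2/SPhos closes C4–C4a by intramolecular Negishi coupling to 12.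

2. Step 4. What may go wrong: sluggish enamine addition to the doubly ortho-substituted formyl group, erosion of anti selectivity or epimerisation of the aldol aldehyde before reduction, a second aldol on another formyl group, or hydride attack on the aryl formyl groups.

   Fallback (sets out from trialdehyde 7, returns at aldol aldehyde 9): commercial (E)-4-methylpent-2-ene is metalated at its methyl group (n-BuLi, KOtBu, THF, −50 °C), borylated with B(OiPr)3 and transesterified with pinacol to the (E)-allylboronate F7. Chiral phosphoric acid-catalysed allylboration of one formyl group of 7 (3 equiv) with F7 and (R)-TRIP (the enantiomer expected to direct Re-face attack) in toluene at −30 °C proceeds through the closed six-membered chair transition state and should give the anti homoallylic alcohol F8. Ozonolysis (O3, CH2Cl2, −78 °C; PPh3) cuts the vinyl group to the aldol aldehyde 9, which is reduced with NaBH(OAc)3 as in step 4 to 10.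

3. Step 7. What may go wrong: over-reduction of the formyl groups (to hydroxymethyl or methyl) and hydrogenolytic opening of the benzylic C2–O1 bond during the slow removal of the last, chelated benzyl groups.

   Fallback (sets out from 12, returns at 13): Lewis-acid debenzylation with BCl3 and pentamethylbenzene as benzyl-cation scavenger in CH2Cl2 at −78 °C, where the benzyl ethers ortho to carbonyl groups are cleaved by chelation while the non-chelated ring ether should persist (no new compound, F0).

**Further compounds**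
F1 | step 6 | 2,4,6-tris(benzyloxy)-5-[(1R,2R)-3-{[tert-butyl(dimethyl)silyl]oxy}-1-hydroxy-2-(propan-2-yl)propyl]benzene-1,3-dicarbaldehyde | CC(C)(C)[Si](C)(C)OC[C@@H](C(C)C)[C@H](c1c(OCc2ccccc2)c(C=O)c(OCc2ccccc2)c(C=O)c1OCc1ccccc1)O
F2 | step 6 | 2,4,6-tris(benzyloxy)-5-[(1R,2R)-1-[3,5-bis(benzyloxy)-4-(3-methylbutanoyl)phenoxy]-3-{[tert-butyl(dimethyl)silyl]oxy}-2-(propan-2-yl)propyl]benzene-1,3-dicarbaldehyde | CC(C)(C)[Si](C)(C)OC[C@@H](C(C)C)[C@H](c1c(OCc2ccccc2)c(C=O)c(OCc2ccccc2)c(C=O)c1OCc1ccccc1)Oc1cc(OCc2ccccc2)c(C(=O)CC(C)C)c(OCc2ccccc2)c1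
F3 | step 6 | 2,4,6-tris(benzyloxy)-5-[(1R,2R)-1-[3,5-bis(benzyloxy)-2-iodo-4-(3-methylbutanoyl)phenoxy]-3-{[tert-butyl(dimethyl)silyl]oxy}-2-(propan-2-yl)propyl]benzene-1,3-dicarbaldehyde | CC(C)(C)[Si](C)(C)OC[C@@H](C(C)C)[C@H](c1c(OCc2ccccc2)c(C=O)c(OCc2ccccc2)c(C=O)c1OCc1ccccc1)Oc1cc(OCc2ccccc2)c(C(=O)CC(C)C)c(OCc2ccccc2)c1I
F4 | step 6 | 2,4,6-tris(benzyloxy)-5-[(1R,2R)-1-[3,5-bis(benzyloxy)-2-iodo-4-(3-methylbutanoyl)phenoxy]-3-hydroxy-2-(propan-2-yl)propyl]benzene-1,3-dicarbaldehyde | OC[C@@H](C(C)C)[C@H](c1c(OCc2ccccc2)c(C=O)c(OCc2ccccc2)c(C=O)c1OCc1ccccc1)Oc1cc(OCc2ccccc2)c(C(=O)CC(C)C)c(OCc2ccccc2)c1I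
F5 | step 6 | 2,4,6-tris(benzyloxy)-5-[(1R,2S)-1-[3,5-bis(benzyloxy)-2-iodo-4-(3-methylbutanoyl)phenoxy]-3-iodo-2-(propan-2-yl)propyl]benzene-1,3-dicarbaldehyde | IC[C@@H](C(C)C)[C@H](c1c(OCc2ccccc2)c(C=O)c(OCc2ccccc2)c(C=O)c1OCc1ccccc1)Oc1cc(OCc2ccccc2)c(C(=O)CC(C)C)c(OCc2ccccc2)c1I
F6 | step 6 | {(2S,3R)-3-[3,5-bis(benzyloxy)-2-iodo-4-(3-methylbutanoyl)phenoxy]-2-(propan-2-yl)-3-[2,4,6-tris(benzyloxy)-3,5-diformylphenyl]propyl}zinc iodide | I[Zn]C[C@@H](C(C)C)[C@H](c1c(OCc2ccccc2)c(C=O)c(OCc2ccccc2)c(C=O)c1OCc1ccccc1)Oc1cc(OCc2ccccc2)c(C(=O)CC(C)C)c(OCc2ccccc2)c1I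
F7 | step 4 | 4,4,5,5-tetramethyl-2-[(2E)-4-methylpent-2-en-1-yl]-1,3,2-dioxaborolane | CC(C)/C=C/CB1OC(C)(C)C(C)(C)O1
F8 | step 4 | 2,4,6-tris(benzyloxy)-5-[(1R,2R)-1-hydroxy-2-(propan-2-yl)but-3-en-1-yl]benzene-1,3-dicarbaldehyde | C=C[C@@H](C(C)C)[C@H](c1c(OCc2ccccc2)c(C=O)c(OCc2ccccc2)c(C=O)c1OCc1ccccc1)O
F0 | step 7 | none | none
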